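**Assumptions.** (1) The target's stereocentre is (R), as in rosmarinic acid and danshensu. (2) Sodium (R)-danshensu and methyl coumalate are purchasable.

## Retrosynthetic overview
- Eritrichin is the (R)-danshensu ester of 4-(3,4-dihydroxyphenyl)-6,7-dihydroxy-2-naphthoic acid. Cut the ester, with all phenols and the danshensu CO2H carried as methyl groups, to give a naphthoic acid and a chiral-pool hydroxy ester.
- The naphthalene's second ring is made in one step. A symmetrical 4,5-dimethoxybenzyne is desymmetrised by [4+2] cycloaddition to the pseudo-aromatic 3-aryl-2-pyrone-5-carboxylate, and CO2 loss re-aromatises the new ring. The 1,3 relationship of aryl and ester is fixed by the pyrone substitution pattern.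
- The arylpyrone comes from methyl coumalate (a malic acid derivative) by C3 bromination and Suzuki coupling with 3,4-dimethoxyphenylboronic acid.
- The only stereocentre comes from (R)-danshensu and is never touched. A final global BBr3 demethylation gives the target.

## Route

**Step 1**
Reactants: 1 (sodium (R)-danshensu)
Product: 2 (methyl (R)-3-(3,4-dimethoxyphenyl)-2-hydroxypropanoate)
Conditions: MeI (4 equiv), K2CO3 (4 equiv), DMF, N2, rt, 16 h
Reagents that add atoms: iodomethane, CI (leaves three CH3 groups)
Why: K2CO3/MeI is a chemoselective O-methylation of the two phenols and the carboxylate; the secondary alcohol is not deprotonated. The stereocentre is chiral-pool (R) and is not epimerised under these mild conditions.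

**Step 2**
Reactants: 3 (methyl coumalate)
Product: 4 (methyl 3-bromo-2-oxo-2H-pyran-5-carboxylate)
Conditions: (i) Br2, CH2Cl2, rt; (ii) Et3N, 0 °C
Reagents that add atoms: bromine, BrBr (leaves Br)
Why: Br2 adds across C3=C4 of the pyrone. Et3N then removes the acidic C3–H by E1cB and expels Br from C4, leaving the 3-bromopyrone (bromination–dehydrobromination as for 2-pyrones generally). The bromination is done before any electron-rich arene is present.

**Step 3**
Reactants: 4; 5 (3,4-dimethoxyphenylboronic acid)
Product: 6 (methyl 3-(3,4-dimethoxyphenyl)-2-oxo-2H-pyran-5-carboxylate)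
Conditions: Pd(PPh3)4 (5 mol%), CsF (2.5 equiv), 1,4-dioxane, 80 °C
Reagents that add atoms: none (5 is the coupling partner)
Why: Suzuki–Miyaura coupling at the vinyl bromide. Anhydrous fluoride activation avoids hydroxide, which would open the pyrone lactone. No stereocentre is formed.

**Step 4 (key step)**
Reactants: 6; 7 (2-amino-4,5-dimethoxybenzoic acid)
Product: 8 (methyl 4-(3,4-dimethoxyphenyl)-6,7-dimethoxy-2-naphthoate)
Conditions: 7 (2.5 equiv) in MeCN added over 1 h to 6 and isoamyl nitrite (3 equiv), cat. TFA, propylene oxide, 1,2-dichloroethane, reflux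
Reagents that add atoms: none (N2, CO2 and isoamyl alcohol are lost)
Why: Diazotisation gives 4,5-dimethoxybenzenediazonium-2-carboxylate, which loses N2 and CO2 to give 4,5-dimethoxybenzyne in situ. The electron-rich aryne pairs well with the electron-poor coumalate diene (inverse-demand [4+2] cycloaddition). This breaks the pyrone's pseudo-aromaticity, and retro-[4+2] loss of CO2 from the bridged lactone builds the new aromatic ring. The aryne is symmetrical, so the product is a single regioisomer: pyrone C3 (aryl) becomes naphthalene C4, C4–H becomes C3, C5 (CO2Me) becomes C2 and C6–H becomes C1. No stereocentre is formed.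
Proposed new method: closest known reaction is aryne + 2-pyrone Diels–Alder/decarboxylative aromatisation and coumalate inverse-demand cycloadditions. The specific 3-aryl coumalate/dimethoxybenzyne pairing is extrapolated, and the slow addition keeps free aniline low so it does not open the pyrone.

**Step 5**
Reactants: 8
Product: 9 (4-(3,4-dimethoxyphenyl)-6,7-dimethoxy-2-naphthoic acid)
Conditions: LiOH·H2O (5 equiv), THF/H2O 3:1, 50 °C; then 1 M HCl
Reagents that add atoms: water, O (supplies the carboxylic acid OH)
Why: Saponification of the unhindered methyl ester. The aryl methyl ethers are inert and there is no stereocentre.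

**Step 6**
Reactants: 9; 2
Product: 10 (methyl (R)-3-(3,4-dimethoxyphenyl)-2-{[4-(3,4-dimethoxyphenyl)-6,7-dimethoxy-2-naphthoyl]oxy}propanoate)
Conditions: EDC·HCl (1.5 equiv), DMAP (0.2 equiv), CH2Cl2, 0 °C → rt
Reagents that add atoms: none
Why: Steglich esterification of the secondary α-hydroxy ester. The C–O bond of the alcohol is retained, so the (R) centre is untouched, and the mild conditions at 0 °C to rt limit epimerisation.

**Step 7**
Reactants: 10
Product: 11 (eritrichin)
Conditions: BBr3 (15 equiv), CH2Cl2, −78 °C → rt, 16 h; quench with ice-water
Reagents that add atoms: none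
Why: BBr3 cleaves all four aryl methyl ethers, the two danshensu aryl methyl ethers and the terminal methyl ester to give catechols and the free acid. The aroyl ester survives because its alkyl carbon is a secondary, α-carboxy-substituted centre that is resistant to SN2 cleavage. The stereocentre is not involved, and the water quench hydrolyses the borate complexes.

## Compound list
1 | sodium (2R)-3-(3,4-dihydroxyphenyl)-2-hydroxypropanoate ((R)-danshensu Na) | [Na+].O=C([O-])[C@H](O)Cc1ccc(O)c(O)c1 | starting material
2 | methyl (R)-3-(3,4-dimethoxyphenyl)-2-hydroxypropanoate | COC(=O)[C@H](O)Cc1ccc(OC)c(OC)c1 | intermediate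
3 | methyl coumalate | COC(=O)C1=COC(=O)C=C1 | starting material
4 | methyl 3-bromo-2-oxo-2H-pyran-5-carboxylate | COC(=O)C1=COC(=O)C(Br)=C1 | intermediate
5 | 3,4-dimethoxyphenylboronic acid | COc1ccc(B(O)O)cc1OC | starting material
6 | methyl 3-(3,4-dimethoxyphenyl)-2-oxo-2H-pyran-5-carboxylate | COC(=O)C1=COC(=O)C(=C1)c1ccc(OC)c(OC)c1 | intermediate
7 | 2-amino-4,5-dimethoxybenzoic acid | OC(=O)c1cc(OC)c(OC)cc1N | starting material
8 | methyl 4-(3,4-dimethoxyphenyl)-6,7-dimethoxy-2-naphthoate | COC(=O)c1cc(-c2ccc(OC)c(OC)c2)c2cc(OC)c(OC)cc2c1 | intermediate
9 | 4-(3,4-dimethoxyphenyl)-6,7-dimethoxy-2-naphthoic acid | COc1cc2cc(C(=O)O)cc(-c3ccc(OC)c(OC)c3)c2cc1OC | intermediate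
10 | methyl (R)-2-aroyloxy-3-(3,4-dimethoxyphenyl)propanoate (tetramethoxynaphthoyl ester) | COC(=O)[C@H](OC(=O)c1cc(-c2ccc(OC)c(OC)c2)c2cc(OC)c(OC)cc2c1)Cc1ccc(OC)c(OC)c1 | intermediate
11 | eritrichin | O=C(O[C@H](Cc1ccc(O)c(O)c1)C(=O)O)c1cc(-c2ccc(O)c(O)c2)c2cc(O)c(O)cc2c1 | target

**Total steps:** 7. **Longest linear sequence:** 6 steps, from methyl coumalate (3) through 4, 6, 8, 9 and 10 to 11. The danshensu branch adds one step.

**Three steps most likely to fail**
1. **Step 4 (aryne/pyrone cycloaddition).** The aniline may open the pyrone, the aryne may be consumed by side reactions, or the electron-rich diazonium carboxylate may decompose poorly. Fallback: generate the aryne from 4,5-dimethoxy-2-(trimethylsilyl)phenyl triflate with CsF in MeCN (fluoride-triggered, no free amine or nitrite). Alternatively, run the cycloaddition on bromopyrone 4 and then do the Suzuki coupling on the resulting 4-bromonaphthoate.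
2. **Step 7 (global BBr3 demethylation).** Seven methyl groups must come off without cleaving the aroyl ester or racemising the α-acyloxy acid. Fallback: switch the protecting-group strategy to benzyl ethers and a benzyl ester, using 3,4-bis(benzyloxy)phenylboronic acid and a bis(benzyloxy)aryne precursor, and finish by Pd/C hydrogenolysis at rt and 1 atm.
3. **Step 3 (Suzuki coupling on the base-sensitive 3-bromopyrone).** Fallback: change the order so that aryne cycloaddition on 4 gives methyl 4-bromo-6,7-dimethoxy-2-naphthoate. Couple that with boronic acid 5 on the aromatic ring, or use a Stille coupling with the aryl stannane, and then continue with steps 5–7.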